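## Structural features

The target is a 2,4-disubstituted furan. Furan C-2 is bonded directly to C-2 of a 1,4-benzoquinone ring, and furan C-4 carries a 1-acyloxy-4-methylpent-3-enyl chain. The only stereocentre is the furylic carbinol carbon, which is (R). It bears the 3-methylbutanoate, the furan and a CH2 leading to a trisubstituted olefin, and it has no neighbouring stereocentre, so it must be set by reagent control. The fragile groups are the quinone (Michael acceptor and oxidant), the electron-rich furan, the furylic ester (ionisable to a furan-stabilised cation, with racemisation or elimination) and the electron-rich trisubstituted olefin. The usual answer to a quinone is a protected hydroquinone and a final oxidation, which here would have to spare the furan, the olefin and the ester. The real difficulty is therefore the furan C-2–quinone C-2 bond, together with the quinone oxidation level and the 2,4-pattern on a furan whose cheap precursors are 3-monosubstituted. The key step exploits the fact that the furan α-C–H remote from the side chain (C-5 of a 3-substituted furan, C-2 of the target) is an enol-ether-type nucleophile and a quinone ring C–H carbon is a Michael acceptor. The two C–H carbons can therefore be joined directly, with the quinone acting as both partner and oxidant.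

## Logic of the disconnections

8 to 7. The C3=C4 double bond of the pentenyl chain is cut and the isopropylidene terminus removed, leaving the terminal vinyl group of 7. A trisubstituted olefin is about as nucleophilic toward an acid-activated quinone as a furan α-carbon, whereas a terminal vinyl group is far less so. Holding the two methyl groups back until after the key step removes the one serious chemoselectivity problem of that step. It also lets the chain come from a simple allyl transfer instead of a linear prenyl transfer, which is awkward because prenyl metals add through their γ-carbon. The forward step must exchange the olefin terminus in the presence of a quinone without touching the quinone C=C bonds or the stereocentre.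

7 to 4 + 5 (key disconnection). The bond between furan C-5 and quinone C-2 is cut, and each fragment keeps a hydrogen. The polarity is matched, and 5 can serve as electrophile and as oxidant for the hydroquinone first formed. No halogen, metal or O-protecting group is needed, and the quinone oxidation level arrives with the fragment. Compound 7, with two rings and a redox-sensitive core, falls to a 3-monosubstituted furan and the simplest quinone. The forward step must distinguish the two α-positions of 4 (C-5 against C-2), leave the furylic C–O bond intact under acid, and stop at mono-substitution.

4 to 3. The acyl C–O bond of the ester is cut. The ester is placed before the key step for two reasons. The acylated carbinol is bulkier and inductively withdrawing, which should steer the electrophile away from C-2. A free furylic alcohol would also be more open to ionisation and to oxidation by 5. The forward step must acylate oxygen without breaking the C–O bond of the stereocentre.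

3 to 1. The C1–C2 bond of the butenyl chain is cut, giving 1 and an allyl nucleophile. This disconnection sets the only stereocentre. The gain is a commercial 3-substituted furan that already has the correct attachment point. The forward step must deliver allyl to the Re face of a small heteroaryl aldehyde under reagent control.

## Other disconnections considered

Alternative 1: The first plan to come to mind cuts the furan–arene bond as a Pd cross-coupling. 5-Bromofuran-3-carbaldehyde A1 would be coupled with a 2,5-dimethoxyphenylboron reagent to give 5-(2,5-dimethoxyphenyl)furan-3-carbaldehyde A2. Asymmetric carbinol construction would give alcohol A3, followed by acylation and a final oxidative demethylation. This plan brings in a halogen, a boron group and two O-methyl groups that are absent from the target, and A1 is itself at least one step from commercial material. Its last step must oxidise a dimethoxyarene selectively beside an electron-rich 2-arylfuran, a trisubstituted olefin and a furylic ester. It needs at least six steps against four, so the chosen plan is preferred on step economy and on the redox risk at the end.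

Alternative 2: The furan ring is built de novo by cutting O1–C2. The forward key step would be Ag(I)- or Au(I)-catalysed 5-endo-dig cycloisomerisation and dehydration of the 3-alkyne-1,2-diol A4. That precursor has a quaternary carbinol next to the acyloxy stereocentre, so it needs an alkynylation of an α-oxygenated ketone and protecting-group work, and acyl migration between the three neighbouring oxygens is a risk. The ring it builds can be bought as 1, and the quinone would still have to be unmasked afterwards. The chosen plan is shorter and avoids creating and then destroying a second stereocentre.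

Alternative 3: A biomimetic plan also cuts O1–C2, but through a quinone methide. The alkylquinone enal A5 would tautomerise to an o-quinone methide, the formyl oxygen would add to the methide carbon, and proton loss would give the furylhydroquinone A6, which would then be oxidised. A5 is a Morita–Baylis–Hillman-type allylic ester with a (Z)-trisubstituted enal. It is open to SN2' displacement of the carboxylate and to E/Z isomerisation through the dienol, and quinone methides dimerise readily. The precursor is thus harder to make and keep than the target, and the sequence ends one oxidation level too low.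

Key step: step 3

Assumption: the stereocentre in the target SMILES is (R) by CIP analysis (O > furyl C > CH2 > H). The allylborane is taken as the commercial salt-free solution and is defined here by its SMILES, with Ipc groups derived from (−)-α-pinene.

## Route

Step 1
Reactants: 1 furan-3-carbaldehyde
Product: 3 (R)-1-(furan-3-yl)but-3-en-1-ol, via diisopinocampheylborinate 2 (not isolated)
Conditions: (+)-Ipc2B(allyl) (1.3 equiv), Et2O–pentane, −78 °C; then 3 M NaOH, 30% H2O2, 0 °C → rt
Reagents that add atoms: (+)-B-allyldiisopinocampheylborane, C=CCB([C@H]1C[C@H]2C[C@@H]([C@@H]1C)C2(C)C)[C@H]1C[C@H]2C[C@@H]([C@@H]1C)C2(C)C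
Why: Brown asymmetric allylboration through a closed chair Zimmerman–Traxler transition state; the isopinocampheyl groups from (−)-α-pinene should direct allyl transfer to the Re face of the aldehyde, the mirror image of the Si-face preference of the (+)-α-pinene-derived reagent with aryl aldehydes, which gives the (R)-carbinol. Oxidative work-up cleaves the borinate 2 to the alcohol.

Step 2
Reactants: 3 (R)-1-(furan-3-yl)but-3-en-1-ol
Product: 4 (R)-1-(furan-3-yl)but-3-en-1-yl 3-methylbutanoate
Conditions: 3-methylbutanoic acid (1.3 equiv), DCC (1.4 equiv), DMAP (10 mol %), CH2Cl2, 0 °C → rt
Reagents that add atoms: 3-methylbutanoic acid, CC(C)CC(=O)O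
Why: Steglich esterification; acylation takes place at oxygen under neutral conditions, so the C–O bond of the stereocentre is never broken and the configuration is retained.

Step 3
Reactants: 4 (R)-1-(furan-3-yl)but-3-en-1-yl 3-methylbutanoate; 5 1,4-benzoquinone
Product: 7 (R)-1-[5-(3,6-dioxocyclohexa-1,4-dien-1-yl)furan-3-yl]but-3-en-1-yl 3-methylbutanoate, via furylhydroquinone 6 (not isolated)
Conditions: 5 (3 equiv), Sc(OTf)3 (5 mol %), MeCN, 0 °C → rt, dark
Reagents that add atoms: none
Why: Sc(III) coordinates a carbonyl oxygen of 5, the furan α-carbon C-5 of 4 adds to the quinone ring carbon in a Friedel–Crafts-type conjugate addition, and loss of the proton from the oxocarbenium intermediate followed by enolisation gives the furylhydroquinone 6. A second equivalent of 5 then oxidises 6 to 7, which is favourable because the donor-substituted hydroquinone is the stronger reductant. The closest known reaction type is the acid-promoted substitutive addition of alkylfurans and indoles to p-benzoquinone (oxidative arylation of quinones). No ring is closed and no stereocentre is formed; the existing one is untouched as long as the furylic C–O bond does not ionise, which the low catalyst loading and temperature are chosen to ensure. α-Attack over β-attack follows from the oxocarbenium stabilisation of the intermediate. C-5 over C-2 should follow from the branched acyloxyalkyl group at C-3, which shields C-2 and, being inductively withdrawing, lacks the activating effect of a plain alkyl group. Furan over olefin is secured because a terminal vinyl group is orders of magnitude less nucleophilic than a furan α-carbon. Mono-substitution is favoured by the excess of 5, which is more electrophilic than the donor-substituted product.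

Step 4
Reactants: 7 (R)-1-[5-(3,6-dioxocyclohexa-1,4-dien-1-yl)furan-3-yl]but-3-en-1-yl 3-methylbutanoate
Product: 8 (R)-1-[5-(3,6-dioxocyclohexa-1,4-dien-1-yl)furan-3-yl]-4-methylpent-3-en-1-yl 3-methylbutanoate
Conditions: 2-methylbut-2-ene (large excess, co-solvent), Grubbs II (5 mol %), CH2Cl2, 35 °C, sealed tube
Reagents that add atoms: 2-methylbut-2-ene, CC=C(C)C
Why: Olefin cross-metathesis of a terminal olefin with 2-methylbut-2-ene, the standard way to turn an allyl into a prenyl group; the trisubstituted product has no E/Z issue. The conjugated, electron-poor quinone C=C bonds and the furan should be inert to the Ru alkylidene (benzoquinones are tolerated as additives in Ru metathesis), and the stereocentre is not involved.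

## Compound list

1 | furan-3-carbaldehyde | O=Cc1ccoc1 | starting material
2 | (R)-1-(furan-3-yl)but-3-en-1-yl diisopinocampheylborinate (Ipc from (−)-α-pinene) | C=CC[C@@H](OB([C@H]1C[C@H]2C[C@@H]([C@@H]1C)C2(C)C)[C@H]1C[C@H]2C[C@@H]([C@@H]1C)C2(C)C)c1ccoc1 | intermediate (not isolated)
3 | (R)-1-(furan-3-yl)but-3-en-1-ol | C=CC[C@@H](O)c1ccoc1 | intermediate
4 | (R)-1-(furan-3-yl)but-3-en-1-yl 3-methylbutanoate | C=CC[C@@H](OC(=O)CC(C)C)c1ccoc1 | intermediate
5 | 1,4-benzoquinone | O=C1C=CC(=O)C=C1 | starting material
6 | (R)-1-[5-(2,5-dihydroxyphenyl)furan-3-yl]but-3-en-1-yl 3-methylbutanoate | C=CC[C@@H](OC(=O)CC(C)C)c1coc(-c2cc(O)ccc2O)c1 | intermediate (not isolated)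
7 | (R)-1-[5-(3,6-dioxocyclohexa-1,4-dien-1-yl)furan-3-yl]but-3-en-1-yl 3-methylbutanoate | C=CC[C@@H](OC(=O)CC(C)C)c1coc(C2=CC(=O)C=CC2=O)c1 | intermediate
8 | (R)-1-[5-(3,6-dioxocyclohexa-1,4-dien-1-yl)furan-3-yl]-4-methylpent-3-en-1-yl 3-methylbutanoate (CNP0219765.1) | CC(C)=CC[C@@H](OC(=O)CC(C)C)c1coc(C2=CC(=O)C=CC2=O)c1 | target

## Step count and least certain steps

Total step count: 4. Longest linear sequence: 4 steps (1 → 3 → 4 → 7 → 8).

Step 3 (key step). Three things could go wrong:
- Regiocontrol between the two furan α-positions could erode, with attack at C-2 next to the side chain, because the bias is steric and only weakly electronic.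
- The Lewis acid could ionise the furylic C–O bond, with loss of the ester and of optical purity.
- The product could be arylated a second time.

Fallback, setting out from 4 and returning at 7: Ir-catalysed C–H borylation ([Ir(OMe)(cod)]2, dtbpy, B2pin2, rt) is governed by sterics and should select the unhindered α-position. It would give (R)-1-[5-(4,4,5,5-tetramethyl-1,3,2-dioxaborolan-2-yl)furan-3-yl]but-3-en-1-yl 3-methylbutanoate F1. Suzuki–Miyaura coupling with 2-bromo-1,4-dimethoxybenzene (Pd(dppf)Cl2, K3PO4, dioxane–water) would give (R)-1-[5-(2,5-dimethoxyphenyl)furan-3-yl]but-3-en-1-yl 3-methylbutanoate F2. Oxidative demethylation with ceric ammonium nitrate (MeCN–water, 0 °C) would then rejoin the route at 7.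

Step 4. The quinone could deactivate the Ru alkylidene by redox chemistry or chelation. Conversion could stall at the propenyl stage through incomplete secondary metathesis. Ru hydrides could cause double-bond migration.

Fallback, setting out from 4 and returning at 8: the metathesis is moved ahead of the aryl union and the quinone is carried masked, so that neither a quinone meets the catalyst nor an acid-activated quinone meets the trisubstituted olefin. Cross-metathesis of 4 with 2-methylbut-2-ene would give (R)-1-(furan-3-yl)-4-methylpent-3-en-1-yl 3-methylbutanoate F3. Steric Ir-catalysed C–H borylation would give (R)-4-methyl-1-[5-(4,4,5,5-tetramethyl-1,3,2-dioxaborolan-2-yl)furan-3-yl]pent-3-en-1-yl 3-methylbutanoate F4. Suzuki–Miyaura coupling with 2-bromo-1,4-dimethoxybenzene would give (R)-1-[5-(2,5-dimethoxyphenyl)furan-3-yl]-4-methylpent-3-en-1-yl 3-methylbutanoate F5. Ceric ammonium nitrate oxidation would deliver 8.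

Step 1. Facial discrimination could be insufficient with a small, flat heteroaryl aldehyde. The furan could be partly oxidised during the peroxide work-up. Separation from the terpene alcohol could be laborious.

Fallback, setting out from 1 and returning at 3: addition of allylmagnesium bromide (THF, −78 °C) would give racemic 1-(furan-3-yl)but-3-en-1-ol F6. Lipase-catalysed kinetic resolution by acylation (Candida antarctica lipase B, vinyl acetate, MTBE) should, by the empirical rule for secondary alcohols with an aryl and a CH2R substituent, acylate the (R)-enantiomer to (R)-1-(furan-3-yl)but-3-en-1-yl acetate F7. This is separated from the unreacted (S)-enantiomer of F6, and methanolysis (K2CO3, MeOH) would give 3. The price is that at most half of the material is used.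

## Further compounds

F1 | step 3 | (R)-1-[5-(4,4,5,5-tetramethyl-1,3,2-dioxaborolan-2-yl)furan-3-yl]but-3-en-1-yl 3-methylbutanoate | C=CC[C@@H](OC(=O)CC(C)C)c1coc(B2OC(C)(C)C(C)(C)O2)c1
F2 | step 3 | (R)-1-[5-(2,5-dimethoxyphenyl)furan-3-yl]but-3-en-1-yl 3-methylbutanoate | C=CC[C@@H](OC(=O)CC(C)C)c1coc(-c2cc(OC)ccc2OC)c1
F3 | step 4 | (R)-1-(furan-3-yl)-4-methylpent-3-en-1-yl 3-methylbutanoate | CC(C)=CC[C@@H](OC(=O)CC(C)C)c1ccoc1
F4 | step 4 | (R)-4-methyl-1-[5-(4,4,5,5-tetramethyl-1,3,2-dioxaborolan-2-yl)furan-3-yl]pent-3-en-1-yl 3-methylbutanoate | CC(C)=CC[C@@H](OC(=O)CC(C)C)c1coc(B2OC(C)(C)C(C)(C)O2)c1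
F5 | step 4 | (R)-1-[5-(2,5-dimethoxyphenyl)furan-3-yl]-4-methylpent-3-en-1-yl 3-methylbutanoate | CC(C)=CC[C@@H](OC(=O)CC(C)C)c1coc(-c2cc(OC)ccc2OC)c1
F6 | step 1 | racemic 1-(furan-3-yl)but-3-en-1-ol | C=CCC(O)c1ccoc1
F7 | step 1 | (R)-1-(furan-3-yl)but-3-en-1-yl acetate | C=CC[C@@H](OC(C)=O)c1ccoc1
A1 | alternative 1 | 5-bromofuran-3-carbaldehyde | O=Cc1coc(Br)c1
A2 | alternative 1 | 5-(2,5-dimethoxyphenyl)furan-3-carbaldehyde | O=Cc1coc(-c2cc(OC)ccc2OC)c1
A3 | alternative 1 | (R)-1-[5-(2,5-dimethoxyphenyl)furan-3-yl]-4-methylpent-3-en-1-ol | CC(C)=CC[C@@H](O)c1coc(-c2cc(OC)ccc2OC)c1
A4 | alternative 2 | (4R)-1-(2,5-dimethoxyphenyl)-3-hydroxy-3-(hydroxymethyl)-7-methyloct-6-en-1-yn-4-yl 3-methylbutanoate (C-3 configuration immaterial) | CC(C)=CC[C@@H](OC(=O)CC(C)C)C(O)(CO)C#Cc1cc(OC)ccc1OC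
A5 | alternative 3 | (2Z,4R)-1-(3,6-dioxocyclohexa-1,4-dien-1-yl)-3-formyl-7-methylocta-2,6-dien-4-yl 3-methylbutanoate | CC(C)=CC[C@@H](OC(=O)CC(C)C)/C(C=O)=C/CC1=CC(=O)C=CC1=O
A6 | alternative 3 | (R)-1-[5-(2,5-dihydroxyphenyl)furan-3-yl]-4-methylpent-3-en-1-yl 3-methylbutanoate | CC(C)=CC[C@@H](OC(=O)CC(C)C)c1coc(-c2cc(O)ccc2O)c1
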